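Ring B is not carried in as an aryl unit; it is built on the finished chromone. The disconnection cuts C1'–C2' and C5'–C6': C2', C3'(OMe), C4'(OMe) and C5' with its oxygen come from 3,4-dimethoxyfuran, C1' and C6' from a terminal alkyne on C2. One operation, a Lewis-acid-assisted [4+2] cycloaddition and acid opening of the oxygen bridge, closes ring B. It exploits the fact that ring B carries adjacent methoxy groups at C3' and C4' and a free hydroxyl at C5' beside the unsubstituted C6': the furan oxygen becomes that hydroxyl. The precursor is 7-(benzyloxy)-2-ethynyl-5,6-dimethoxychromone, made from an acetophenone through the chromone-2-carbaldehyde.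

Key step: step 7

Assumption: compounds 1, 6, 10 and 12 are bought; adduct 13 forms as a racemate whose two bridgehead centres are lost within the same step, so the route needs no stereocontrol.

Step 1
Reactants: 1 2',4'-dihydroxy-6'-methoxyacetophenone
Product: 2 4'-(benzyloxy)-2'-hydroxy-6'-methoxyacetophenone
Conditions: BnBr (1.05 equiv), K2CO3 (1.2 equiv), acetone, reflux
Reagents that add atoms: benzyl bromide, BrCc1ccccc1
Why: Williamson etherification; the 2'-OH is hydrogen-bonded to the acetyl carbonyl and far less nucleophilic, so one equivalent of benzyl bromide should alkylate only the 4'-OH.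

Step 2
Reactants: 2 4'-(benzyloxy)-2'-hydroxy-6'-methoxyacetophenone
Product: 4 4'-(benzyloxy)-2',5'-dihydroxy-6'-methoxyacetophenone, via potassium aryl 5'-sulfate 3 (not isolated)
Conditions: K2S2O8 (1.1 equiv), aq. KOH, pyridine, 0 °C to rt; acidify to pH 5 and extract unchanged 2; aqueous layer: aq. HCl, Na2SO3, 80 °C, under N2
Reagents that add atoms: potassium peroxodisulfate, [K+].[K+].[O-]S(=O)(=O)OOS(=O)(=O)[O-]
Why: Elbs persulfate oxidation: the phenoxide of 2 attacks the peroxide oxygen through C5', the only carbon para to the free 2'-oxygen, and the aryl sulfate is then cleaved by warm dilute acid, which the benzyl ether and the ketone should tolerate.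

Step 3
Reactants: 4 4'-(benzyloxy)-2',5'-dihydroxy-6'-methoxyacetophenone
Product: 5 4'-(benzyloxy)-2'-hydroxy-5',6'-dimethoxyacetophenone
Conditions: Me2SO4 (1.05 equiv), K2CO3 (1.2 equiv), acetone, reflux, under N2
Reagents that add atoms: dimethyl sulfate, COS(=O)(=O)OC
Why: Selective Williamson O-methylation; the new 5'-OH is an ordinary phenol while the 2'-OH stays chelated to the ketone, so one equivalent of dimethyl sulfate should methylate only O5'.

Step 4
Reactants: 5 4'-(benzyloxy)-2'-hydroxy-5',6'-dimethoxyacetophenone; 6 ethyl diethoxyacetate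
Product: 8 7-(benzyloxy)-2-(diethoxymethyl)-5,6-dimethoxy-4H-chromen-4-one, via acetal 1,3-diketone 7 (not isolated)
Conditions: NaH (3.5 equiv), THF, 0 °C to reflux; AcOH quench; then conc. H2SO4 (cat.), dry EtOH, reflux
Reagents that add atoms: none
Why: Crossed Claisen condensation of the phenoxide–enolate dianion with an inductively activated ester that does not self-condense, then acid-catalysed cyclodehydration of the 2-hydroxyaryl 1,3-diketone (6-exo-trig hemiketal formation and loss of water) to the chromone, with the diethyl acetal retained in dry ethanol.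

Step 5
Reactants: 8 7-(benzyloxy)-2-(diethoxymethyl)-5,6-dimethoxy-4H-chromen-4-one
Product: 9 7-(benzyloxy)-5,6-dimethoxy-4-oxo-4H-chromene-2-carbaldehyde
Conditions: 3 M aq. HCl, THF, 50 °C; dry by azeotrope with toluene
Reagents that add atoms: water, O
Why: Acid-catalysed acetal hydrolysis; the chromone, the aryl methyl ethers and the benzyl ether are stable to dilute aqueous acid at this temperature, and no redox step is needed to reach the aldehyde.

Step 6
Reactants: 9 7-(benzyloxy)-5,6-dimethoxy-4-oxo-4H-chromene-2-carbaldehyde; 10 dimethyl (1-diazo-2-oxopropyl)phosphonate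
Product: 11 7-(benzyloxy)-2-ethynyl-5,6-dimethoxy-4H-chromen-4-one
Conditions: K2CO3 (2 equiv), MeOH–THF, 0 °C to rt, short reaction time
Reagents that add atoms: none
Why: Ohira–Bestmann (Seyferth–Gilbert) homologation: methanolysis of the acetyl group frees the diazomethylphosphonate anion, Horner–Wadsworth–Emmons-type olefination gives a diazoalkene that loses N2 and rearranges by 1,2-hydrogen shift to the alkyne, and because C3 is the electron-rich α-carbon of a vinylogous ester the conjugate addition of methanol that troubles ordinary enals is not expected.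

Step 7
Reactants: 11 7-(benzyloxy)-2-ethynyl-5,6-dimethoxy-4H-chromen-4-one; 12 3,4-dimethoxyfuran
Product: 14 7-(benzyloxy)-2-(3-hydroxy-4,5-dimethoxyphenyl)-5,6-dimethoxy-4H-chromen-4-one, via oxanorbornadiene adduct 13 (not isolated)
Conditions: 12 (3 equiv, added slowly), Sc(OTf)3 (10 mol %), 4 Å MS, CH2Cl2, 0 °C to rt; then CSA (20 mol %), rt
Reagents that add atoms: none
Why: Proposed new method: binding of Sc(OTf)3 between the C4 carbonyl and the 5-OMe oxygen gives the chromone benzopyrylium character, which should lower the LUMO of the C2 ethynyl group enough for a normal-demand [4+2] cycloaddition with the electron-rich furan, after which acid ionises one bridge C–O bond of the 7-oxanorbornadiene and loss of the proton on the oxygen-bearing carbon aromatises the ring. The closest known reaction type is the Diels–Alder addition of furans to ester- or ketone-activated alkynes followed by acid isomerisation of the oxanorbornadiene to a phenol, which has not been shown for an alkyne activated only vinylogously through a chromone. Ring B closes by an intermolecular suprafacial [4+2] cycloaddition that forms C1'–C2' and C5'–C6' together, not by cyclisation of a chain, and the second stage closes no ring. The two bridgehead centres of 13 arise as a racemate with their relative configuration fixed by the bicycle, and both are destroyed on aromatisation, so 14 has no stereocentre. The selectivity needed is the direction of bridge opening: cleavage at C2' gives a cation with charge on C2', C4' (stabilised by its methoxy group) and C6' and none on C1', whereas cleavage at C5' would put charge on C1' next to the metal-bound, electron-poor chromonyl group, so the oxygen should stay on C5'. The symmetric furan leaves no regiochemical question in the cycloaddition, and the C2=C3 bond of the pyranone ring is a far poorer dienophile than the alkyne.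

Step 8
Reactants: 14 7-(benzyloxy)-2-(3-hydroxy-4,5-dimethoxyphenyl)-5,6-dimethoxy-4H-chromen-4-one
Product: 15 7,5'-dihydroxy-5,6,3',4'-tetramethoxyflavone
Conditions: H2 (1 atm), 10% Pd/C, EtOAc–MeOH, rt
Reagents that add atoms: none
Why: Hydrogenolysis of the aryl benzyl ether; at one atmosphere and room temperature the chromone C2=C3 bond, the ketone and the methyl ethers should not be touched.

Compound list
1 | 2',4'-dihydroxy-6'-methoxyacetophenone | CC(=O)c1c(O)cc(O)cc1OC | starting material
2 | 4'-(benzyloxy)-2'-hydroxy-6'-methoxyacetophenone | CC(=O)c1c(O)cc(OCc2ccccc2)cc1OC | intermediate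
3 | potassium 3-acetyl-6-(benzyloxy)-4-hydroxy-2-methoxyphenyl sulfate (carried on in water) | CC(=O)c1c(O)cc(OCc2ccccc2)c(OS(=O)(=O)[O-])c1OC.[K+] | intermediate
4 | 4'-(benzyloxy)-2',5'-dihydroxy-6'-methoxyacetophenone | CC(=O)c1c(O)cc(OCc2ccccc2)c(O)c1OC | intermediate
5 | 4'-(benzyloxy)-2'-hydroxy-5',6'-dimethoxyacetophenone | CC(=O)c1c(O)cc(OCc2ccccc2)c(OC)c1OC | intermediate
6 | ethyl diethoxyacetate | CCOC(=O)C(OCC)OCC | starting material
7 | 1-[4-(benzyloxy)-2-hydroxy-5,6-dimethoxyphenyl]-4,4-diethoxybutane-1,3-dione (carried on crude) | CCOC(OCC)C(=O)CC(=O)c1c(O)cc(OCc2ccccc2)c(OC)c1OC | intermediate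
8 | 7-(benzyloxy)-2-(diethoxymethyl)-5,6-dimethoxy-4H-chromen-4-one | CCOC(OCC)c1cc(=O)c2c(OC)c(OC)c(OCc3ccccc3)cc2o1 | intermediate
9 | 7-(benzyloxy)-5,6-dimethoxy-4-oxo-4H-chromene-2-carbaldehyde | O=Cc1cc(=O)c2c(OC)c(OC)c(OCc3ccccc3)cc2o1 | intermediate
10 | dimethyl (1-diazo-2-oxopropyl)phosphonate | COP(=O)(OC)C(=[N+]=[N-])C(C)=O | starting material
11 | 7-(benzyloxy)-2-ethynyl-5,6-dimethoxy-4H-chromen-4-one | C#Cc1cc(=O)c2c(OC)c(OC)c(OCc3ccccc3)cc2o1 | intermediate
12 | 3,4-dimethoxyfuran | COc1cocc1OC | starting material
13 | 7-(benzyloxy)-2-[(1R,4S)-5,6-dimethoxy-7-oxabicyclo[2.2.1]hepta-2,5-dien-2-yl]-5,6-dimethoxy-4H-chromen-4-one, racemic, one enantiomer drawn (carried on in solution) | COC1=C(OC)[C@@H]2O[C@H]1C=C2c3cc(=O)c4c(OC)c(OC)c(OCc5ccccc5)cc4o3 | intermediate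
14 | 7-(benzyloxy)-2-(3-hydroxy-4,5-dimethoxyphenyl)-5,6-dimethoxy-4H-chromen-4-one | COc1cc(-c2cc(=O)c3c(OC)c(OC)c(OCc4ccccc4)cc3o2)cc(O)c1OC | intermediate
15 | 7,5'-dihydroxy-5,6,3',4'-tetramethoxyflavone | COc1cc(-c2cc(=O)c3c(OC)c(OC)c(O)cc3o2)cc(O)c1OC | target

Total step count: 8. Longest linear sequence: 8 steps (1 to 15); compounds 6, 10 and 12 are bought.

Steps most likely to fail

Step 7, the only step that bears the label "Proposed new method:", carries the main risk. The furan may add through its α-carbon to the activated alkyne or to C2 in a Friedel–Crafts-type conjugate addition instead of cycloadding. It may also be destroyed by acid before it reacts. The bridge may open in the other direction, or the enol ether of the adduct may hydrolyse before aromatisation. The fallback uses known flavone chemistry, sets out from acetophenone 5 and returns to the route at target 15. Claisen–Schmidt condensation of 5 with bought 3-(benzyloxy)-4,5-dimethoxybenzaldehyde (COc1cc(C=O)cc(OCc2ccccc2)c1OC; KOH, EtOH, rt) should give (E)-1-[4-(benzyloxy)-2-hydroxy-5,6-dimethoxyphenyl]-3-[3-(benzyloxy)-4,5-dimethoxyphenyl]prop-2-en-1-one F1. Oxidative cyclisation of the 2'-hydroxychalcone with catalytic I2 in DMSO at 120 °C should give 7-(benzyloxy)-2-[3-(benzyloxy)-4,5-dimethoxyphenyl]-5,6-dimethoxy-4H-chromen-4-one F2. Hydrogenolysis of both benzyl ethers (H2, Pd/C) then gives 15.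

Step 6 is the second risk. Methoxide may attack C2 and open the pyranone ring, methanol may add to the conjugated alkyne once it has formed, and the terminal alkyne may oligomerise under base. The fallback avoids alkoxide, sets out from aldehyde 9 and returns at alkyne 11. Dibromo-olefination of 9 (CBr4, PPh3, CH2Cl2, 0 °C; first stage of the Corey–Fuchs sequence) should give 7-(benzyloxy)-2-(2,2-dibromoethenyl)-5,6-dimethoxy-4H-chromen-4-one F3. Palladium-catalysed removal of the bromine trans to the ring (Bu3SnH, Pd(PPh3)4 cat., toluene, rt) should give 7-(benzyloxy)-2-[(Z)-2-bromoethenyl]-5,6-dimethoxy-4H-chromen-4-one F4. Anti elimination of HBr with DBU (MeCN, rt to 50 °C) then gives 11.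

Step 2 is the third risk. Conversion in the persulfate oxidation may stay low, the electron-rich phenoxide may be over-oxidised to dark polymeric material, and some benzyl ether may be lost during the acid hydrolysis of the sulfate. The fallback sets out from phenol 2 and returns at hydroquinone 4. Teuber oxidation of 2 with potassium nitrosodisulfonate, (KSO3)2NO (KH2PO4 buffer, acetone–water, rt), should give 2-acetyl-5-(benzyloxy)-3-methoxycyclohexa-2,5-diene-1,4-dione F5. Reduction of this para-quinone with Na2S2O4 (EtOAc–water, rt) then gives 4.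

Further compounds
F1 | step 7 | (E)-1-[4-(benzyloxy)-2-hydroxy-5,6-dimethoxyphenyl]-3-[3-(benzyloxy)-4,5-dimethoxyphenyl]prop-2-en-1-one | COc1cc(/C=C/C(=O)c2c(O)cc(OCc3ccccc3)c(OC)c2OC)cc(OCc2ccccc2)c1OC
F2 | step 7 | 7-(benzyloxy)-2-[3-(benzyloxy)-4,5-dimethoxyphenyl]-5,6-dimethoxy-4H-chromen-4-one | COc1cc(-c2cc(=O)c3c(OC)c(OC)c(OCc4ccccc4)cc3o2)cc(OCc2ccccc2)c1OC
F3 | step 6 | 7-(benzyloxy)-2-(2,2-dibromoethenyl)-5,6-dimethoxy-4H-chromen-4-one | BrC(Br)=Cc1cc(=O)c2c(OC)c(OC)c(OCc3ccccc3)cc2o1
F4 | step 6 | 7-(benzyloxy)-2-[(Z)-2-bromoethenyl]-5,6-dimethoxy-4H-chromen-4-one | Br/C=C\c1cc(=O)c2c(OC)c(OC)c(OCc3ccccc3)cc2o1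
F5 | step 2 | 2-acetyl-5-(benzyloxy)-3-methoxycyclohexa-2,5-diene-1,4-dione | CC(=O)C1=C(OC)C(=O)C(OCc2ccccc2)=CC1=O
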